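The 3,6-dihydroxy-2,2,6-trimethylcyclohexyl ring (C1 carries the side chain) is disconnected between the methylene C5 and the methyl carbinol carbon C6. The key step exploits this tertiary carbinol beside a ring CH2 as the hydrate of a 1-methylcyclohexene: ring-closing metathesis forges the C5=C6 olefin and closes the carbocycle in one operation from an acyclic diene in which an allyl carbinol (C3–C5) and an ethylidene group (C6) flank the gem-dimethyl carbon C2 and the stereocentre C1. Because the C3 and C6 hydroxyls are cis-1,4, the homoallylic C3–OH then directs epoxidation, and hydride opening gives the tertiary alcohol. C1 stems from Claisen chirality transfer, C3 from allylboration, the chain carbinol from (R)-linalool.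

Key step: step 8

Remark: ring locants C1–C6 used below are those of the cyclohexyl unit of the target (C1 side chain, C2 CMe2, C3 CHOH, C4 and C5 CH2, C6 C(CH3)OH). Assumption: ylide 7, vinyl iodide 10 and the 1 M solution of (+)-Ipc2B(allyl) (the enantiomer made from (−)-α-pinene) are taken as catalogue items, and (R)-linalool as enantiomerically pure.

Step 1
Reactants: 1 (R)-(−)-linalool
Product: 3 (3R)-3,7-dimethyloct-6-ene-1,3-diol, via B-alkyl-9-BBN adduct 2 (not isolated)
Conditions: 9-BBN (2.2 equiv), THF, 0 °C to rt; then NaOH aq., H2O2, 0 °C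
Reagents that add atoms: hydrogen peroxide, OO
Why: Hydroboration–oxidation, in which 9-BBN should add anti-Markovnikov only to the monosubstituted vinyl group (the trisubstituted olefin is too hindered) and oxidation with retention gives the primary alcohol, the tertiary carbinol centre of linalool not being involved.

Step 2
Reactants: 3 (3R)-3,7-dimethyloct-6-ene-1,3-diol
Product: 4 (4R)-2,2,4-trimethyl-4-(4-methylpent-3-en-1-yl)-1,3-dioxane
Conditions: 2,2-dimethoxypropane, PPTS (cat.), CH2Cl2, rt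
Reagents that add atoms: 2,2-dimethoxypropane, COC(C)(C)OC
Why: Acid-catalysed transacetalisation should close the six-membered acetonide over the primary and the tertiary hydroxyl, masking both so that the tertiary OH cannot later add to the enone of 8 or form a lactol with aldehyde 6.

Step 3
Reactants: 4 (4R)-2,2,4-trimethyl-4-(4-methylpent-3-en-1-yl)-1,3-dioxane
Product: 6 3-[(4R)-2,2,4-trimethyl-1,3-dioxan-4-yl]propanal, via secondary ozonide 5 (not isolated)
Conditions: O3, CH2Cl2, −78 °C; then PPh3, −78 °C to rt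
Reagents that add atoms: ozone, [O-][O+]=O
Why: Ozonolysis with reductive work-up, in which the electron-rich trisubstituted olefin is cleaved through the ozonide and PPh3 reduces it to the aldehyde while the acetal is inert at low temperature.

Step 4
Reactants: 6 3-[(4R)-2,2,4-trimethyl-1,3-dioxan-4-yl]propanal; 7 3-(triphenyl-λ5-phosphanylidene)butan-2-one
Product: 8 (3E)-3-methyl-6-[(4R)-2,2,4-trimethyl-1,3-dioxan-4-yl]hex-3-en-2-one
Conditions: toluene, 90 °C
Reagents that add atoms: none
Why: Wittig olefination with a ketone-stabilised α-methyl ylide, which should give the trisubstituted enone with the acyl group trans to the chain (E) under the usual thermodynamic control of stabilised ylides.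

Step 5
Reactants: 8 (3E)-3-methyl-6-[(4R)-2,2,4-trimethyl-1,3-dioxan-4-yl]hex-3-en-2-one
Product: 9 (2S,3E)-3-methyl-6-[(4R)-2,2,4-trimethyl-1,3-dioxan-4-yl]hex-3-en-2-ol
Conditions: (R)-2-methyl-CBS-oxazaborolidine (15 mol %), catecholborane, toluene, −78 °C; NaOH aq. work-up
Reagents that add atoms: none
Why: Corey–Bakshi–Shibata reduction, in which the (R)-oxazaborolidine binds the ketone with the α-methylalkenyl group as the large and methyl as the small substituent and delivers hydride 1,2 to one face, so the (S)-carbinol is set by the catalyst.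

Step 6
Reactants: 9 (2S,3E)-3-methyl-6-[(4R)-2,2,4-trimethyl-1,3-dioxan-4-yl]hex-3-en-2-ol; 10 1-iodo-2-methylprop-1-ene
Product: 12 (3R,4E)-2,2,4-trimethyl-3-{2-[(4R)-2,2,4-trimethyl-1,3-dioxan-4-yl]ethyl}hex-4-enal, via allyl vinyl ether 11 (not isolated)
Conditions: CuI (10 mol %), 3,4,7,8-tetramethyl-1,10-phenanthroline (20 mol %), Cs2CO3, o-xylene, 120 °C
Reagents that add atoms: none
Why: Domino Ullmann-type copper-catalysed O-vinylation and aliphatic Claisen rearrangement, in which the [3,3] shift should run through the chair with the carbinol methyl equatorial so that the (S)-carbinol and the (E)-olefin are relayed (1,3-chirality transfer) into the stereocentre that becomes ring C1, next to the new quaternary carbon C2.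

Step 7
Reactants: 12 (3R,4E)-2,2,4-trimethyl-3-{2-[(4R)-2,2,4-trimethyl-1,3-dioxan-4-yl]ethyl}hex-4-enal
Product: 14 (4R,6R,7E)-5,5,7-trimethyl-6-{2-[(4R)-2,2,4-trimethyl-1,3-dioxan-4-yl]ethyl}nona-1,7-dien-4-ol, via diisopinocampheylborinate 13 (not isolated)
Conditions: (+)-Ipc2B(allyl), Et2O, −100 to −78 °C; then NaOH aq., H2O2, 0 °C to rt
Reagents that add atoms: (+)-B-allyldiisopinocampheylborane, C=CCB([C@H]1C[C@H]2C[C@@H]([C@@H]1C)C2(C)C)[C@H]1C[C@H]2C[C@@H]([C@@H]1C)C2(C)C
Why: Brown allylboration, in which the closed chair transition state of the (−)-α-pinene-derived borane should add allyl to the Re face of the neopentylic aldehyde (reagent control, as with pivalaldehyde), setting the (4R) carbinol that becomes ring C3.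

Step 8
Reactants: 14 (4R,6R,7E)-5,5,7-trimethyl-6-{2-[(4R)-2,2,4-trimethyl-1,3-dioxan-4-yl]ethyl}nona-1,7-dien-4-ol
Product: 15 (1R,5R)-4,6,6-trimethyl-5-{2-[(4R)-2,2,4-trimethyl-1,3-dioxan-4-yl]ethyl}cyclohex-3-en-1-ol
Conditions: second-generation Grubbs catalyst (H2IMes)(PCy3)Cl2Ru=CHPh (5 mol %), CH2Cl2 (0.005 M), 40 °C
Reagents that add atoms: none
Why: Ring-closing olefin metathesis by the metal alkylidene [2+2]/retro-[2+2] mechanism: the ruthenium alkylidene loads on the terminal vinyl group, forms a ruthenacyclobutane with the trisubstituted ethylidene olefin and cycloreverts, joining the former vinyl CH (ring C5) to the methyl-bearing olefin carbon (ring C6) and expelling propene. The closest known type is RCM of 1,6-dienes with a free homoallylic hydroxyl to 1-methylcyclohexenes. The six-membered carbocycle is closed by olefin formation between the two chain ends, and the gem-dimethyl carbon C2 and the branching at C1 favour the folded conformer. No stereocentre is created; C1 and C3 are untouched, and the C5=C6 olefin stores the later tertiary carbinol. The step needs ring closure to win over intermolecular cross-metathesis, which high dilution and the presence of only one unhindered olefin (the ethylidene end cannot dimerise) should secure.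

Step 9
Reactants: 15 (1R,5R)-4,6,6-trimethyl-5-{2-[(4R)-2,2,4-trimethyl-1,3-dioxan-4-yl]ethyl}cyclohex-3-en-1-ol
Product: 16 (1S,3R,5S,6R)-4,4,6-trimethyl-5-{2-[(4R)-2,2,4-trimethyl-1,3-dioxan-4-yl]ethyl}-7-oxabicyclo[4.1.0]heptan-3-ol
Conditions: VO(acac)2 (5 mol %), t-BuOOH, CH2Cl2, 0 °C to rt
Reagents that add atoms: tert-butyl hydroperoxide, CC(C)(C)OO
Why: Vanadium-catalysed hydroxyl-directed epoxidation, in which the peroxide bound to the homoallylic C3 hydroxyl should deliver oxygen to the ring face that this hydroxyl occupies, which is also the face anti to the C1 side chain, so that the epoxide is cis to C3–OH and the C6–O bond has the configuration of the target.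

Step 10
Reactants: 16 (1S,3R,5S,6R)-4,4,6-trimethyl-5-{2-[(4R)-2,2,4-trimethyl-1,3-dioxan-4-yl]ethyl}-7-oxabicyclo[4.1.0]heptan-3-ol
Product: 17 (1S,2S,4R)-1,3,3-trimethyl-2-{2-[(4R)-2,2,4-trimethyl-1,3-dioxan-4-yl]ethyl}cyclohexane-1,4-diol
Conditions: LiAlH4, THF, 0 °C to reflux
Reagents that add atoms: none
Why: Hydride reduction of a trisubstituted epoxide (SN2, trans-diaxial opening), in which hydride should attack the secondary carbon C5 so that the C6–O bond is retained and becomes the tertiary alcohol, cis to C3–OH and trans to the C1 chain.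

Step 11
Reactants: 17 (1S,2S,4R)-1,3,3-trimethyl-2-{2-[(4R)-2,2,4-trimethyl-1,3-dioxan-4-yl]ethyl}cyclohexane-1,4-diol
Product: 18 (1S,2S,4R)-2-[(3R)-3,5-dihydroxy-3-methylpentyl]-1,3,3-trimethylcyclohexane-1,4-diol
Conditions: AcOH/THF/H2O (3:1:1), rt
Reagents that add atoms: none
Why: Acetal hydrolysis, in which the strained acetonide on a tertiary oxygen should cleave under mild aqueous acid that does not ionise the tertiary alcohols.

Step 12
Reactants: 18 (1S,2S,4R)-2-[(3R)-3,5-dihydroxy-3-methylpentyl]-1,3,3-trimethylcyclohexane-1,4-diol; 19 umbelliferone (7-hydroxy-2H-chromen-2-one)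
Product: 20 7-{[(3R)-5-[(1S,3R,6S)-3,6-dihydroxy-2,2,6-trimethylcyclohexyl]-3-hydroxy-3-methylpentyl]oxy}-2H-chromen-2-one (CNP0210598.1)
Conditions: PPh3, DIAD, THF, 0 °C to rt
Reagents that add atoms: none
Why: Mitsunobu etherification, in which only the primary hydroxyl should form the oxyphosphonium ion and be displaced by the acidic phenol, the neopentylic secondary and the two tertiary hydroxyls being too hindered, so no stereocentre is touched.

Compound list
1 | (R)-(−)-linalool, (3R)-3,7-dimethylocta-1,6-dien-3-ol | CC(C)=CCC[C@@](C)(O)C=C | starting material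
2 | B-[(3S)-3-hydroxy-3,7-dimethyloct-6-en-1-yl]-9-borabicyclo[3.3.1]nonane | CC(C)=CCC[C@@](C)(O)CCB1C2CCCC1CCC2 | intermediate
3 | (3R)-3,7-dimethyloct-6-ene-1,3-diol | CC(C)=CCC[C@@](C)(O)CCO | intermediate
4 | (4R)-2,2,4-trimethyl-4-(4-methylpent-3-en-1-yl)-1,3-dioxane | CC(C)=CCC[C@@]1(C)OC(C)(C)OCC1 | intermediate
5 | 3,3-dimethyl-5-{2-[(4R)-2,2,4-trimethyl-1,3-dioxan-4-yl]ethyl}-1,2,4-trioxolane (both epimers at the trioxolane CH) | CC1(C)OOC(CC[C@@]2(C)OC(C)(C)OCC2)O1 | intermediate
6 | 3-[(4R)-2,2,4-trimethyl-1,3-dioxan-4-yl]propanal | O=CCC[C@@]1(C)OC(C)(C)OCC1 | intermediate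
7 | 3-(triphenyl-λ5-phosphanylidene)butan-2-one | CC(=O)C(C)=P(c1ccccc1)(c1ccccc1)c1ccccc1 | starting material
8 | (3E)-3-methyl-6-[(4R)-2,2,4-trimethyl-1,3-dioxan-4-yl]hex-3-en-2-one | CC(=O)/C(C)=C/CC[C@@]1(C)OC(C)(C)OCC1 | intermediate
9 | (2S,3E)-3-methyl-6-[(4R)-2,2,4-trimethyl-1,3-dioxan-4-yl]hex-3-en-2-ol | C[C@H](O)/C(C)=C/CC[C@@]1(C)OC(C)(C)OCC1 | intermediate
10 | 1-iodo-2-methylprop-1-ene | CC(C)=CI | starting material
11 | (4R)-2,2,4-trimethyl-4-[(3E,5S)-4-methyl-5-(2-methylprop-1-en-1-yloxy)hex-3-en-1-yl]-1,3-dioxane | CC(C)=CO[C@@H](C)/C(C)=C/CC[C@@]1(C)OC(C)(C)OCC1 | intermediate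
12 | (3R,4E)-2,2,4-trimethyl-3-{2-[(4R)-2,2,4-trimethyl-1,3-dioxan-4-yl]ethyl}hex-4-enal | C/C=C(\C)[C@H](C(C)(C)C=O)CC[C@@]1(C)OC(C)(C)OCC1 | intermediate
13 | O-bis[(1S,2R,3S,5S)-2,6,6-trimethylbicyclo[3.1.1]heptan-3-yl]boranyl derivative of 14 | C/C=C(\C)[C@@H](CC[C@@]1(C)OC(C)(C)OCC1)C(C)(C)[C@@H](CC=C)OB([C@H]1C[C@H]2C[C@@H]([C@@H]1C)C2(C)C)[C@H]1C[C@H]2C[C@@H]([C@@H]1C)C2(C)C | intermediate
14 | (4R,6R,7E)-5,5,7-trimethyl-6-{2-[(4R)-2,2,4-trimethyl-1,3-dioxan-4-yl]ethyl}nona-1,7-dien-4-ol | C/C=C(\C)[C@@H](CC[C@@]1(C)OC(C)(C)OCC1)C(C)(C)[C@H](O)CC=C | intermediate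
15 | (1R,5R)-4,6,6-trimethyl-5-{2-[(4R)-2,2,4-trimethyl-1,3-dioxan-4-yl]ethyl}cyclohex-3-en-1-ol | CC1(C)[C@H](O)CC=C(C)[C@H]1CC[C@@]2(C)OC(C)(C)OCC2 | intermediate
16 | (1S,3R,5S,6R)-4,4,6-trimethyl-5-{2-[(4R)-2,2,4-trimethyl-1,3-dioxan-4-yl]ethyl}-7-oxabicyclo[4.1.0]heptan-3-ol (epoxide cis to OH, trans to the chain) | CC1(C)[C@H](O)C[C@@H]2O[C@]2(C)[C@H]1CC[C@@]3(C)OC(C)(C)OCC3 | intermediate
17 | (1S,2S,4R)-1,3,3-trimethyl-2-{2-[(4R)-2,2,4-trimethyl-1,3-dioxan-4-yl]ethyl}cyclohexane-1,4-diol | CC1(C)[C@H](O)CC[C@](C)(O)[C@H]1CC[C@@]2(C)OC(C)(C)OCC2 | intermediate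
18 | (1S,2S,4R)-2-[(3R)-3,5-dihydroxy-3-methylpentyl]-1,3,3-trimethylcyclohexane-1,4-diol | CC1(C)[C@H](O)CC[C@](C)(O)[C@H]1CC[C@@](C)(O)CCO | intermediate
19 | umbelliferone, 7-hydroxy-2H-chromen-2-one | Oc1ccc2ccc(=O)oc2c1 | starting material
20 | 7-{[(3R)-5-[(1S,3R,6S)-3,6-dihydroxy-2,2,6-trimethylcyclohexyl]-3-hydroxy-3-methylpentyl]oxy}-2H-chromen-2-one | CC1(C)[C@H](O)CC[C@](C)(O)[C@H]1CC[C@@](C)(O)CCOc1ccc2ccc(=O)oc2c1 | target

Total step count: 12. Longest linear sequence: 12 steps (1 to 20); 7, 10 and 19 are bought.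

Steps most likely to fail

Step 6. The copper-mediated O-vinylation of the hindered secondary allylic alcohol may stall, and the thermal rearrangement may leak through the chair with the carbinol methyl axial, which erodes the configuration at ring C1. The fallback sets out from 9 and uses an ester-enolate Claisen rearrangement, whose axial silyloxy group enforces the equatorial methyl. Acylation with isobutyryl chloride (Et3N, DMAP, CH2Cl2) should give the isobutyrate F1. LiN(iPr)2 and Me3SiCl in THF at −78 °C should give the trimethylsilyl ketene acetal F2. On warming, Ireland–Claisen rearrangement should give the silyl ester F3, which is hydrolysed on work-up to the acid F4. LiAlH4 should reduce F4 to the neopentylic alcohol F5, and Dess–Martin oxidation comes back to the route at 12.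

Step 8. Metathesis at the hindered ethylidene olefin may be slow, so that cross-metathesis of the terminal vinyl group between two molecules or olefin migration takes over. The fallback sets out from 14 and makes the same C5=C6 bond by reductive carbonyl coupling. Silylation (t-BuMe2SiOTf, 2,6-lutidine) should give the silyl ether F8. Ozonolysis of both olefins (O3, then PPh3) should give the keto aldehyde F9. Intramolecular McMurry coupling (TiCl3(DME)1.5, Zn–Cu couple, DME, reflux, high dilution) should give the cyclohexene silyl ether F10, and Bu4NF comes back to the route at 15.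

Step 7. Reagent control may not override the bias of the β-branched neopentylic aldehyde, or the addition may be too slow at low temperature, which gives poor facial selectivity at the carbinol that becomes ring C3. The fallback sets out from 12 and moves the stereo-determining event to a catalyst-controlled ketone reduction. Allylmagnesium bromide should give the dienol as both C4 epimers F6. Dess–Martin oxidation (NaHCO3 buffer) should give the β,γ-unsaturated ketone F7. CBS reduction with (S)-2-methyl-CBS-oxazaborolidine and catecholborane (tert-alkyl as the large, CH2 as the small substituent) comes back to the route at 14.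

Further compounds
F1 | step 6 | (2S,3E)-3-methyl-6-[(4R)-2,2,4-trimethyl-1,3-dioxan-4-yl]hex-3-en-2-yl 2-methylpropanoate | CC(C)C(=O)O[C@@H](C)/C(C)=C/CC[C@@]1(C)OC(C)(C)OCC1
F2 | step 6 | trimethylsilyl ketene acetal of F1 | CC(C)=C(O[Si](C)(C)C)O[C@@H](C)/C(C)=C/CC[C@@]1(C)OC(C)(C)OCC1
F3 | step 6 | trimethylsilyl (3R,4E)-2,2,4-trimethyl-3-{2-[(4R)-2,2,4-trimethyl-1,3-dioxan-4-yl]ethyl}hex-4-enoate | C/C=C(\C)[C@H](C(C)(C)C(=O)O[Si](C)(C)C)CC[C@@]1(C)OC(C)(C)OCC1
F4 | step 6 | (3R,4E)-2,2,4-trimethyl-3-{2-[(4R)-2,2,4-trimethyl-1,3-dioxan-4-yl]ethyl}hex-4-enoic acid | C/C=C(\C)[C@H](C(C)(C)C(=O)O)CC[C@@]1(C)OC(C)(C)OCC1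
F5 | step 6 | (3R,4E)-2,2,4-trimethyl-3-{2-[(4R)-2,2,4-trimethyl-1,3-dioxan-4-yl]ethyl}hex-4-en-1-ol | C/C=C(\C)[C@H](C(C)(C)CO)CC[C@@]1(C)OC(C)(C)OCC1
F6 | step 7 | (6R,7E)-5,5,7-trimethyl-6-{2-[(4R)-2,2,4-trimethyl-1,3-dioxan-4-yl]ethyl}nona-1,7-dien-4-ol, both C4 epimers | C/C=C(\C)[C@@H](CC[C@@]1(C)OC(C)(C)OCC1)C(C)(C)C(O)CC=C
F7 | step 7 | (6R,7E)-5,5,7-trimethyl-6-{2-[(4R)-2,2,4-trimethyl-1,3-dioxan-4-yl]ethyl}nona-1,7-dien-4-one | C/C=C(\C)[C@@H](CC[C@@]1(C)OC(C)(C)OCC1)C(C)(C)C(=O)CC=C
F8 | step 8 | tert-butyldimethylsilyl ether of 14 | C/C=C(\C)[C@@H](CC[C@@]1(C)OC(C)(C)OCC1)C(C)(C)[C@@H](CC=C)O[Si](C)(C)C(C)(C)C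
F9 | step 8 | (3R,5S)-5-acetyl-3-{[tert-butyl(dimethyl)silyl]oxy}-4,4-dimethyl-7-[(4R)-2,2,4-trimethyl-1,3-dioxan-4-yl]heptanal | CC(=O)[C@@H](CC[C@@]1(C)OC(C)(C)OCC1)C(C)(C)[C@@H](CC=O)O[Si](C)(C)C(C)(C)C
F10 | step 8 | tert-butyldimethylsilyl ether of 15 | CC1(C)[C@H](O[Si](C)(C)C(C)(C)C)CC=C(C)[C@H]1CC[C@@]2(C)OC(C)(C)OCC2
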